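## Retrosynthetic overview

1. Target 15 ⇐ angeloylation of O-3 in diol 14 ⇐ α-methylenation (C13) of ester 11 ⇐ methyl addition to the C4 ketone and α′-hydroxylation at C3 of enone ester 8. Eudesmane numbering is used: ring A = C1–C5 and C10, ring B = C5–C10, side chain C11–C13, β = face of the C10 methyl.
2. 8 ⇐ one-pot annulation of 3-methylcyclohex-2-enone 4 (ring A, bought) with ester acetal 3. C9–C10 forms by copper-catalysed asymmetric conjugate addition of an alkylzirconocene, C5–C6 by Mukaiyama closure of the resulting enol ether onto the acetal, and C5=C6 by loss of methanol. Ring B is the only ring that is made.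
3. Enabling feature: the carbinol carbon C4 of ring A is the neighbour of C5. At the ketone level ring A is the β-methyl enone C4(=O)–C5=C10(CH3), so its C5–C10 edge is electrophilic at C10 and then nucleophilic at C5, and the C5=C6 bond of ring B is the α,β-bond of that ketone.
4. 3 ⇐ acidic methanolysis of lactone acetal 2 ⇐ auxiliary-controlled vinyl conjugate addition to menthyloxyfuranone 1. The acetal carbon, β-carbon, α-carbon and carbonyl of 1 become C6, C7, C11 and C12; the vinyl group becomes C8–C9.
5. Stereocentres: C7 from the auxiliary (step 1), C10 from the catalyst (step 3), C3 and C4 from the ring (steps 4 and 5).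

Key step: step 3

Remark: 1 is the enantiomer of the common (5R)-5-(l-menthyloxy)furanone and is taken as purchasable; the ligand enantiomer in step 3 is the one that gives the (R)-3-alkyl-3-methylcyclohexanone series.

## Route

Step 1
Reactants: 1 (5S)-5-[(1S,2R,5S)-menthyloxy]furan-2(5H)-one
Product: 2 (4R,5S)-5-[(1S,2R,5S)-menthyloxy]-4-vinyldihydrofuran-2(3H)-one
Conditions: CH2=CHMgBr (1.5 equiv), CuBr·SMe2 (10 mol%), THF, −78 → −40 °C; aq NH4Cl
Reagents that add atoms: vinylmagnesium bromide, C=C[Mg]Br
Why: Copper-catalysed conjugate addition of the vinyl Grignard reagent to the butenolide should occur anti to the bulky 5-menthyloxy group (auxiliary control), which sets C7 as the 4R centre with the vinyl group trans to the acetal substituent.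

Step 2
Reactants: 2 (4R,5S)-5-[(1S,2R,5S)-menthyloxy]-4-vinyldihydrofuran-2(3H)-one
Product: 3 methyl (3R)-3-(dimethoxymethyl)pent-4-enoate
Conditions: HC(OMe)3, MeOH, TsOH·H2O (5 mol%), rt → 40 °C
Reagents that add atoms: methanol, CO; trimethyl orthoformate, COC(OC)OC
Why: Acid-catalysed transacetalisation with opening of the pseudo-ester (lactone acetal) should give the open methyl ester dimethyl acetal and release the auxiliary, the orthoformate taking up the water, while C7 is not involved.

Step 3
Reactants: 3 methyl (3R)-3-(dimethoxymethyl)pent-4-enoate; 4 3-methylcyclohex-2-en-1-one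
Product: 8 methyl 2-[(2S,4aR)-4a-methyl-8-oxo-2,3,4,4a,5,6,7,8-octahydronaphthalen-2-yl]acetate, via alkylzirconocene 5 (not isolated), via silyl enol ether 6 (not isolated), via methoxy ketone 7 (not isolated)
Conditions: Cp2Zr(H)Cl (1.0 equiv), CH2Cl2, rt; then 4 (1.5 equiv), (CuOTf)2·C6H6 (5 mol%), BINOL-derived N,N-bis(1-phenylethyl)phosphoramidite (12 mol%), TMSCl, Et2O, rt; solvent switch to CH2Cl2, TMSOTf (0.3 equiv), −78 → −20 °C; then DBU, 0 °C → rt
Reagents that add atoms: none
Why: Hydrozirconation of the vinyl group of 3 gives the primary alkylzirconocene 5, which transmetalates to a chiral monovalent copper–phosphoramidite complex and adds 1,4 to enone 4, forming C9–C10 and, with TMSCl, the regiodefined C4–C5 silyl enol ether 6; TMSOTf then ionises the dimethyl acetal to an oxocarbenium ion at C6 that is captured by C5 (C5–C6), and DBU expels methanol from the β-methoxy ketone 7 (E1cB) to leave the C5=C6 enone. The closest known reaction types are the copper-catalysed asymmetric conjugate addition of alkylzirconocenes to 3-methylcyclohex-2-enone and the tandem conjugate addition/Mukaiyama acetal aldol annulation. Ring B closes in a 6-(enolexo)-exo-trig Mukaiyama aldol onto the tethered oxocarbenium ion. The quaternary C10 centre is set by the chiral ligand on copper (catalyst control, C7 being too remote to interfere), C7 is carried in from 3 and never becomes α to a free carbonyl, and the transient C5 and C6 centres of 7 are erased in the elimination. The step needs regiocontrol of the C5 nucleophile and chemoselectivity for the vinyl group: the enol ether is born only at C4–C5 by the conjugate addition itself, closure from C5 is the only one that gives a six-membered ring, and the monosubstituted alkene should be hydrozirconated much faster than the ester is reduced.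

Step 4
Reactants: 8 methyl 2-[(2S,4aR)-4a-methyl-8-oxo-2,3,4,4a,5,6,7,8-octahydronaphthalen-2-yl]acetate
Product: 10 methyl 2-[(2S,4aS,7S)-7-hydroxy-4a-methyl-8-oxo-2,3,4,4a,5,6,7,8-octahydronaphthalen-2-yl]acetate, via 3α-hydroxy epimer 9 (not isolated)
Conditions: NaHMDS (1.1 equiv), THF, −78 °C; 2-(phenylsulfonyl)-3-phenyloxaziridine, −78 °C; aq NH4Cl; then DBU (0.2 equiv), CH2Cl2, rt, argon
Reagents that add atoms: 2-(phenylsulfonyl)-3-phenyloxaziridine, O=S(=O)(c1ccccc1)N1OC1c1ccccc1
Why: Kinetic deprotonation should take the only α-CH2 of the ketone (C3, more acidic than the ester CH2) and the enolate is oxidised by the N-sulfonyloxaziridine (Davis oxidation); the kinetic 3α-alcohol 9 should be converted by base-mediated enolisation into the equatorial 3β-epimer 10, the thermodynamic one because its hydroxyl lies in plane with, and hydrogen-bonded to, the C4 carbonyl.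

Step 5
Reactants: 10 methyl 2-[(2S,4aS,7S)-7-hydroxy-4a-methyl-8-oxo-2,3,4,4a,5,6,7,8-octahydronaphthalen-2-yl]acetate
Product: 11 methyl 2-[(2S,4aS,7S,8R)-7,8-dihydroxy-4a,8-dimethyl-2,3,4,4a,5,6,7,8-octahydronaphthalen-2-yl]acetate
Conditions: MeMgBr (4 equiv), anhydrous CeCl3 (4 equiv), THF, −78 °C; aq NH4Cl
Reagents that add atoms: methylmagnesium bromide, C[Mg]Br
Why: The organocerium reagent should add 1,2 to the ketone much faster than to the methyl ester at −78 °C and without enolisation, and the methyl group should enter from the α-face of the chelated 3β-alkoxy ketone, away from the pseudo-axial C10 methyl that stands 1,3 to C4, which gives the 4β-hydroxyl cis to the 3β-hydroxyl.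

Step 6
Reactants: 11 methyl 2-[(2S,4aS,7S,8R)-7,8-dihydroxy-4a,8-dimethyl-2,3,4,4a,5,6,7,8-octahydronaphthalen-2-yl]acetate
Product: 12 methyl 3-(dimethylamino)-2-[(2R,4aS,7S,8R)-7,8-dihydroxy-4a,8-dimethyl-2,3,4,4a,5,6,7,8-octahydronaphthalen-2-yl]propanoate (both C11 epimers)
Conditions: LDA (3.3 equiv, commercial solution), THF, −78 → −30 °C; Eschenmoser's salt (2 equiv), −78 °C → rt; water
Reagents that add atoms: Eschenmoser's salt (N,N-dimethylmethyleneiminium iodide), C=[N+](C)C.[I-]
Why: Excess LDA should form the bis-alkoxide ester enolate, whose α-carbon (C11) is aminomethylated by the iminium salt (Mannich reaction of an ester enolate); the new C11 centre is of no consequence because it becomes sp2 in the next step.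

Step 7
Reactants: 12 methyl 3-(dimethylamino)-2-[(2R,4aS,7S,8R)-7,8-dihydroxy-4a,8-dimethyl-2,3,4,4a,5,6,7,8-octahydronaphthalen-2-yl]propanoate
Product: 14 methyl 2-[(2R,4aS,7S,8R)-7,8-dihydroxy-4a,8-dimethyl-2,3,4,4a,5,6,7,8-octahydronaphthalen-2-yl]prop-2-enoate, via ammonium iodide 13 (not isolated)
Conditions: MeI (excess), MeOH, rt; then aq NaHCO3, CH2Cl2, rt
Reagents that add atoms: none
Why: N-Methylation gives the ammonium salt 13, which should lose trimethylamine by E1cB elimination under bicarbonate to give the α-methylene ester, conditions too mild to move the C7 hydrogen or the C5=C6 bond.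

Step 8
Reactants: 14 methyl 2-[(2R,4aS,7S,8R)-7,8-dihydroxy-4a,8-dimethyl-2,3,4,4a,5,6,7,8-octahydronaphthalen-2-yl]prop-2-enoate
Product: 15 methyl 2-[(2R,4aS,7S,8R)-8-hydroxy-4a,8-dimethyl-7-{[(2Z)-2-methylbut-2-enoyl]oxy}-2,3,4,4a,5,6,7,8-octahydronaphthalen-2-yl]prop-2-enoate (CNP0283268.1)
Conditions: angelic acid, 2,4,6-trichlorobenzoyl chloride, Et3N, toluene, rt; then 14, 80 °C
Reagents that add atoms: angelic acid ((Z)-2-methylbut-2-enoic acid), C/C=C(/C)C(=O)O
Why: Mixed-anhydride (Yamaguchi-type) esterification should acylate the secondary equatorial C3 hydroxyl and leave the tertiary allylic C4 hydroxyl untouched, and the absence of a nucleophilic catalyst should keep the Z geometry of the angelate.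

## Compound list

1 | (5S)-5-[(1S,2R,5S)-menthyloxy]furan-2(5H)-one | O=C1C=C[C@@H](O[C@H]2C[C@@H](C)CC[C@@H]2C(C)C)O1 | starting material
2 | (4R,5S)-5-[(1S,2R,5S)-menthyloxy]-4-vinyldihydrofuran-2(3H)-one (vinyl trans to menthyloxy) | O=C1C[C@H](C=C)[C@@H](O[C@H]2C[C@@H](C)CC[C@@H]2C(C)C)O1 | intermediate
3 | methyl (3R)-3-(dimethoxymethyl)pent-4-enoate | COC(=O)C[C@H](C=C)C(OC)OC | intermediate
4 | 3-methylcyclohex-2-en-1-one | CC1=CC(=O)CCC1 | starting material
5 | chlorobis(cyclopentadienyl)[(3R)-3-(dimethoxymethyl)-5-methoxy-5-oxopentyl]zirconium | COC(=O)C[C@H](CC[Zr](Cl)(C1C=CC=C1)C1C=CC=C1)C(OC)OC | intermediate (not isolated)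
6 | trimethylsilyl enol ether (C4–OSiMe3, C4=C5) of methyl (3S)-3-(dimethoxymethyl)-5-[(1R)-1-methyl-3-oxocyclohexyl]pentanoate | COC(=O)C[C@H](CC[C@@]1(C)CCCC(O[Si](C)(C)C)=C1)C(OC)OC | intermediate (not isolated)
7 | β-methoxy ketone: 6-methoxy-5,6-dihydro derivative of 8 (mixture at C5 and C6) | COC(=O)C[C@H]1C(OC)C2[C@](C)(CCCC2=O)CC1 | intermediate (not isolated)
8 | methyl 2-[(2S,4aR)-4a-methyl-8-oxo-2,3,4,4a,5,6,7,8-octahydronaphthalen-2-yl]acetate (C4 ketone, C5=C6, 7β-CH2CO2Me, 10β-CH3) | COC(=O)C[C@H]1C=C2[C@](C)(CCCC2=O)CC1 | intermediate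
9 | methyl 2-[(2S,4aS,7R)-7-hydroxy-4a-methyl-8-oxo-2,3,4,4a,5,6,7,8-octahydronaphthalen-2-yl]acetate (3α-OH) | COC(=O)C[C@H]1C=C2[C@](C)(CC[C@@H](O)C2=O)CC1 | intermediate (not isolated)
10 | methyl 2-[(2S,4aS,7S)-7-hydroxy-4a-methyl-8-oxo-2,3,4,4a,5,6,7,8-octahydronaphthalen-2-yl]acetate (3β-OH) | COC(=O)C[C@H]1C=C2[C@](C)(CC[C@H](O)C2=O)CC1 | intermediate
11 | methyl 2-[(2S,4aS,7S,8R)-7,8-dihydroxy-4a,8-dimethyl-2,3,4,4a,5,6,7,8-octahydronaphthalen-2-yl]acetate (3β,4β-diol, 4α-CH3) | COC(=O)C[C@H]1C=C2[C@](C)(CC[C@H](O)[C@]2(C)O)CC1 | intermediate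
12 | methyl 3-(dimethylamino)-2-[(2R,4aS,7S,8R)-7,8-dihydroxy-4a,8-dimethyl-2,3,4,4a,5,6,7,8-octahydronaphthalen-2-yl]propanoate (both C11 epimers) | COC(=O)C(CN(C)C)[C@H]1C=C2[C@](C)(CC[C@H](O)[C@]2(C)O)CC1 | intermediate
13 | trimethylammonium iodide of 12 | COC(=O)C(C[N+](C)(C)C)[C@H]1C=C2[C@](C)(CC[C@H](O)[C@]2(C)O)CC1.[I-] | intermediate (not isolated)
14 | methyl 2-[(2R,4aS,7S,8R)-7,8-dihydroxy-4a,8-dimethyl-2,3,4,4a,5,6,7,8-octahydronaphthalen-2-yl]prop-2-enoate | C=C(C(=O)OC)[C@H]1C=C2[C@](C)(CC[C@H](O)[C@]2(C)O)CC1 | intermediate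
15 | methyl 2-[(2R,4aS,7S,8R)-8-hydroxy-4a,8-dimethyl-7-{[(2Z)-2-methylbut-2-enoyl]oxy}-2,3,4,4a,5,6,7,8-octahydronaphthalen-2-yl]prop-2-enoate | C=C(C(=O)OC)[C@H]1C=C2[C@](C)(CC[C@H](OC(=O)/C(C)=C\C)[C@]2(C)O)CC1 | target

## Step count and risks

Total step count: 8. Longest linear sequence: 8 steps (1 → 15); 4 enters at step 3.

**Step 3.** The Lewis-acid stage may not turn over in the presence of the zirconium and copper residues. Alternatively, the oxocarbenium ion may lose a proton to an enol ether, epimerising C7, faster than C5 attacks it. The fallback sets out from 3 and 4 and comes back at 8, and decouples the two bond formations. The hydrozirconation and copper-catalysed conjugate addition are run to aqueous work-up, which hydrolyses 6 and should give methyl (3S)-3-(dimethoxymethyl)-5-[(1R)-1-methyl-3-oxocyclohexyl]pentanoate F1 after chromatography. TsOH in wet acetone should unmask methyl (3S)-3-formyl-5-[(1R)-1-methyl-3-oxocyclohexyl]pentanoate F2. TsOH in benzene at reflux with removal of water should then effect a Brønsted-acid intramolecular aldol condensation, which can close a six-membered ring only from C5, and give 8. Any C7 epimer formed through the enol of F2 would be a diastereomer of 8 and should be separable.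

**Step 4.** Facial selectivity in the enolate oxidation may be poor and the base equilibration at C3 incomplete, leaving 9 mixed with 10. The fallback sets out from the unequilibrated mixture of 9 and 10 and comes back at 11; it makes the C3 configuration independent of the oxidation. MeMgBr/CeCl3 (conditions of step 5) on the mixture should give 11 together with methyl 2-[(2S,4aS,7R,8R)-7,8-dihydroxy-4a,8-dimethyl-2,3,4,4a,5,6,7,8-octahydronaphthalen-2-yl]acetate F3. Dess–Martin periodinane should oxidise the secondary alcohol of both to methyl 2-[(2S,4aS,8R)-8-hydroxy-4a,8-dimethyl-7-oxo-2,3,4,4a,5,6,7,8-octahydronaphthalen-2-yl]acetate F4. NaBH4 in MeOH at −20 °C should then deliver hydride axially to C3, anti to the axial 4β-hydroxyl, and give the equatorial 3β-alcohol 11.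

**Step 8.** Acylation of the hindered C3 hydroxyl, which is flanked by the fully substituted C4, may be slow, and forcing conditions may isomerise the angelate to the tiglate. The fallback sets out from 14 and comes back at 15; it builds the Z double bond after the ester link. Acylation with 2-[bis(2,2,2-trifluoroethoxy)phosphoryl]propanoic acid (DCC, DMAP, CH2Cl2) should give the 3-O-{2-[bis(2,2,2-trifluoroethoxy)phosphoryl]propanoyl} derivative of 14 F5. A Still–Gennari olefination (KHMDS, 18-crown-6, THF, −78 °C; acetaldehyde) should then give the Z-configured 2-methylbut-2-enoate 15.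

## Further compounds

F1 | step 3 | methyl (3S)-3-(dimethoxymethyl)-5-[(1R)-1-methyl-3-oxocyclohexyl]pentanoate | COC(=O)C[C@H](CC[C@@]1(C)CCCC(=O)C1)C(OC)OC
F2 | step 3 | methyl (3S)-3-formyl-5-[(1R)-1-methyl-3-oxocyclohexyl]pentanoate | COC(=O)C[C@H](CC[C@@]1(C)CCCC(=O)C1)C=O
F3 | step 4 | methyl 2-[(2S,4aS,7R,8R)-7,8-dihydroxy-4a,8-dimethyl-2,3,4,4a,5,6,7,8-octahydronaphthalen-2-yl]acetate | COC(=O)C[C@H]1C=C2[C@](C)(CC[C@@H](O)[C@]2(C)O)CC1
F4 | step 4 | methyl 2-[(2S,4aS,8R)-8-hydroxy-4a,8-dimethyl-7-oxo-2,3,4,4a,5,6,7,8-octahydronaphthalen-2-yl]acetate | COC(=O)C[C@H]1C=C2[C@](C)(CCC(=O)[C@]2(C)O)CC1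
F5 | step 8 | 3-O-{2-[bis(2,2,2-trifluoroethoxy)phosphoryl]propanoyl} derivative of 14 | C=C(C(=O)OC)[C@H]1C=C2[C@](C)(CC[C@H](OC(=O)C(C)P(=O)(OCC(F)(F)F)OCC(F)(F)F)[C@]2(C)O)CC1
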